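The plan rests on reading ring C as a butadiene cycloadduct. Its quaternary carbinol C1' carries both an oxygen and C2 of the dihydrobenzofuran, while the vicinal oxygens at C3' and C4' sit where a cyclohexene double bond would lie. A single enantioselective [4+2] reaction of buta-1,3-diene with 2-acetoxyacrolein, an acrolein whose alpha carbon already bears the C1' oxygen as an acetate, therefore forms C1'–C2' and C5'–C6', closes ring C, sets C1' and delivers C2 as an aldehyde. A syn-aldol with a ring A arylacetyl imide, C–O closure of ring B, hydroxyl-directed epoxidation and trans-diaxial methanolysis then finish the target.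

Key step: step 3

Atom labels: ring A is the arene (C3a–C7a), ring B the dihydrofuran (O1, C2, C3), ring C the cyclohexane (C1'–C6'). These labels are used for all intermediates. The target is (2S,3R,1'S,3'S,4'S), with ring B trans, C1'–OH and C3'–OH cis, and C4'–OMe trans to both.

Assumption: the sense of induction of the binaphthyl diammonium catalyst with butadiene is taken by analogy with other dienes; (S)-1,1'-binaphthyl-2,2'-diamine is written, and should it favour the antipode of 6, the equally available (R)-diamine is used instead.

Step 1
Reactants: 1 2,2-dimethyl-1,3-dioxan-5-one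
Product: 3 2,2-dimethyl-4H-1,3-dioxin-5-yl acetate, via potassium enolate 2 (not isolated)
Conditions: KN(SiMe3)2, THF, −78 °C; then Ac2O (excess), −78 → 0 °C
Reagents that add atoms: acetic anhydride, CC(=O)OC(C)=O; KN(SiMe3)2, C[Si](C)(C)[N-][Si](C)(C)C.[K+] (its potassium is found only in 2)
Why: Enol ester synthesis by O-acylation of a preformed enolate: the hindered silazide deprotonates the symmetrical ketone without hydride transfer or self-aldol, and quenching the hard potassium enolate 2 with excess anhydride favours attack through oxygen.

Step 2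
Reactants: 3 2,2-dimethyl-4H-1,3-dioxin-5-yl acetate
Product: 4 2-acetoxyacrolein
Conditions: PhMe, 110 °C, BHT (trace), acetone distilled off; short-path distillation
Reagents that add atoms: none
Why: Thermal retro-hetero-Diels–Alder fragmentation of the 4H-1,3-dioxin (O1–C2 and O3–C4 break, acetone leaves) unveils the enal under neutral conditions, so the hydrolysis-prone enol acetate never meets acid or base.

Step 3
Reactants: 4 2-acetoxyacrolein; 5 buta-1,3-diene
Product: 6 (S)-1-formylcyclohex-3-en-1-yl acetate
Conditions: (S)-1,1'-binaphthyl-2,2'-diamine (10 mol%), Tf2NH (19 mol%), 5 (5 equiv), EtCN, −20 °C, sealed vessel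
Reagents that add atoms: none
Why: One amino group of the diammonium salt condenses reversibly with the aldehyde of 4 to a protonated aldimine whose lowered LUMO lets s-cis butadiene add in a concerted, suprafacial [4+2] process, and hydrolysis of the product iminium ion releases 6 and the catalyst. The closest known reaction type is the enantioselective Diels–Alder reaction of alpha-acyloxyacroleins with dienes under chiral primary ammonium salt catalysis, here applied to the parent diene. Ring C is closed by intermolecular cycloaddition, C1'–C2' and C5'–C6' being formed together and the new alkene landing at C3'=C4'. C1' is the only new stereocentre and is set by the catalyst: the second ammonium group hydrogen-bonds to the acetate carbonyl, which freezes the iminium conformation, and one naphthyl wall blocks a face of the C=C bond so that the diene approaches from the open face. Only enantiofacial selectivity is needed, because the symmetric diene removes every regiochemical and endo/exo question. Chemoselectivity against polymerisation of 4 is secured by the excess of diene, the low temperature and the fact that 6, lacking a conjugated C=C bond and any alpha hydrogen, can neither react further nor racemise.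

Step 4
Reactants: 7 methyl 3-(4-hydroxy-3-methoxyphenyl)propanoate
Product: 8 methyl 3-[4-(allyloxy)-3-methoxyphenyl]propanoate
Conditions: allyl bromide, K2CO3, acetone, reflux
Reagents that add atoms: allyl bromide, C=CCBr
Why: Williamson ether synthesis in which carbonate deprotonates only the phenol and the allylic bromide is displaced in an SN2 reaction while the methyl ester stays inert.

Step 5
Reactants: 8 methyl 3-[4-(allyloxy)-3-methoxyphenyl]propanoate
Product: 10 methyl 3-(3-allyl-4-hydroxy-5-methoxyphenyl)propanoate, via ortho-dienone 9 (not isolated)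
Conditions: PhNEt2, 200 °C
Reagents that add atoms: none
Why: Aromatic Claisen rearrangement: the [3,3]-sigmatropic shift delivers the allyl group to the only ortho carbon that bears hydrogen (future C3a), since dienone 9 can tautomerise to the phenol whereas migration towards the methoxy-bearing ortho carbon is reversible and the para position is blocked.

Step 6
Reactants: 10 methyl 3-(3-allyl-4-hydroxy-5-methoxyphenyl)propanoate
Product: 11 methyl 3-[3-allyl-5-methoxy-4-(trifluoromethylsulfonyloxy)phenyl]propanoate
Conditions: Tf2O, pyridine, CH2Cl2, 0 °C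
Reagents that add atoms: triflic anhydride, O=S(=O)(OS(=O)(=O)C(F)(F)F)C(F)(F)F
Why: O-Sulfonylation of the phenol installs the leaving group at the future C7a for ring B closure and at the same time lowers the electron density of ring A before the oxidation that follows.

Step 7
Reactants: 11 methyl 3-[3-allyl-5-methoxy-4-(trifluoromethylsulfonyloxy)phenyl]propanoate
Product: 13 2-[3-methoxy-5-(3-methoxy-3-oxopropyl)-2-(trifluoromethylsulfonyloxy)phenyl]acetic acid, via arylacetaldehyde 12 (not isolated)
Conditions: OsO4 (1 mol%), KHSO5 (4 equiv, used as the triple salt 2KHSO5·KHSO4·K2SO4), DMF, rt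
Reagents that add atoms: potassium peroxymonosulfate, [K+].[O-]S(=O)(=O)OO
Why: Osmium-catalysed oxidative cleavage of a terminal alkene with peroxymonosulfate as terminal oxidant cuts the allyl group to arylacetaldehyde 12 and oxidises it on to the acid in the same flask, and the ester, the triflate and the deactivated arene are not attacked.

Step 8
Reactants: 13 2-[3-methoxy-5-(3-methoxy-3-oxopropyl)-2-(trifluoromethylsulfonyloxy)phenyl]acetic acid; 14 (S)-4-benzyloxazolidin-2-one
Product: 16 (S)-4-benzyl-3-(arylacetyl)oxazolidin-2-one (aryl = 3-methoxy-5-(3-methoxy-3-oxopropyl)-2-(trifluoromethylsulfonyloxy)phenyl), via mixed pivalic anhydride 15 (not isolated)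
Conditions: PivCl, Et3N, THF, −20 °C; then 14, LiCl, −20 °C → rt
Reagents that add atoms: pivaloyl chloride, CC(C)(C)C(=O)Cl (its acyl group is found only in 15)
Why: N-Acylation of the oxazolidinone through a mixed anhydride: attack occurs at the unhindered arylacetyl carbonyl of 15, LiCl and Et3N make the carbamate nitrogen nucleophilic enough without a strong base, and the methyl ester and the triflate are left alone.

Step 9
Reactants: 16 (S)-4-benzyl-3-(arylacetyl)oxazolidin-2-one; 6 (S)-1-formylcyclohex-3-en-1-yl acetate
Product: 19 syn-aldol adduct (imide alpha carbon C3 of S configuration bearing the aryl group; C2 carbinol S; C1' S still bearing the acetate; auxiliary 4S), via Z-boron enolate 17 (not isolated), via boron aldolate 18 (not isolated)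
Conditions: Bu2BOTf, Et3N, CH2Cl2, −78 → 0 °C; 6, −78 → 0 °C; then pH 7 buffer, MeOH, H2O2, 0 °C
Reagents that add atoms: dibutylboron triflate, CCCCB(CCCC)OS(=O)(=O)C(F)(F)F (its Bu2B group is found only in 17 and 18)
Why: Evans syn-aldol: soft enolisation gives the Z-boron enolate 17, which adds through a chair Zimmerman–Traxler transition state on the face away from the benzyl group of the (S)-auxiliary and so sets C3 and C2 (syn, which maps onto the trans ring B) under reagent control, because the two nearly equal CH2 arms at C1' leave the non-enolisable aldehyde 6 with almost no facial bias of its own.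

Step 10
Reactants: 19 syn-aldol adduct
Product: 20 (1S,2R)-2-[5-(3-hydroxypropyl)-3-methoxy-2-(trifluoromethylsulfonyloxy)phenyl]-1-[(S)-1-hydroxycyclohex-3-en-1-yl]propane-1,3-diol (tetraol; C2 S, C3 R, C1' S)
Conditions: LiBH4 (excess), MeOH, THF, 0 °C → rt
Reagents that add atoms: none
Why: Borohydride reduction of three acyl groups at once turns the imide and the methyl ester into the two primary alcohols and cleaves the acetate, so that any acetyl shift from the C1' oxygen to the C2 oxygen is harmless, no stereocentre is touched, and the aryl triflate and the alkene are inert to the reagent.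

Step 11
Reactants: 20 tetraol
Product: 21 bis-TBS ether of 20 (both primary hydroxyls silylated; C2–OH and C1'–OH free)
Conditions: TBSCl (2.1 equiv), imidazole, CH2Cl2, 0 °C
Reagents that add atoms: tert-butyldimethylsilyl chloride, CC(C)(C)[Si](C)(C)Cl
Why: Sterically governed silylation in which the two primary hydroxyls react far faster than the neopentyl-type secondary and the tertiary hydroxyl, and blocking C3–CH2OH is essential because that oxygen could also close a five-membered ring onto C7a.

Step 12
Reactants: 21 bis-TBS ether
Product: 22 (2S,3R)-trans-dihydrobenzofuran bearing (S)-1-hydroxycyclohex-3-en-1-yl at C2, CH2OTBS at C3, (CH2)3OTBS at C5 and OMe at C7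
Conditions: Pd(OAc)2 (5 mol%), 2-(di-tert-butylphosphino)-1,1'-binaphthyl (6 mol%), K3PO4, PhMe (degassed), 80 °C
Reagents that add atoms: none
Why: Intramolecular Buchwald–Hartwig-type C–O coupling in which zerovalent palladium inserts into the C7a–OTf bond, the C2 alkoxide binds to give a six-membered palladacycle (preferred to the seven-membered one from C1'–OH), and the bulky electron-rich phosphine drives reductive elimination ahead of beta-hydride elimination, so ring B closes without breaking the C2–O bond and C2 and C3 keep their configuration.

Step 13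
Reactants: 22 dihydrobenzofuran alkene
Product: 23 (1'S,3'S,4'R)-3',4'-epoxide of 22, epoxide oxygen on the same face of ring C as C1'–OH
Conditions: VO(acac)2 (5 mol%), t-BuOOH, CH2Cl2, 0 °C → rt
Reagents that add atoms: tert-butyl hydroperoxide, CC(C)(C)OO
Why: Hydroxyl-directed epoxidation of a tertiary homoallylic cyclohexenol: the vanadium alkoxide of the axial C1'–OH (the large C2 substituent sits equatorial) carries the bound peroxide to the alkene face syn to that hydroxyl and so sets C3' and C4' of the cis-epoxy alcohol.

Step 14
Reactants: 23 epoxide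
Product: 24 target
Conditions: CSA (0.2 equiv), MeOH, 0 °C → rt
Reagents that add atoms: methanol, CO
Why: Acid-catalysed epoxide methanolysis under Fürst–Plattner control: in the half-chair with the large C2 substituent equatorial only attack at C4' runs through a chair-like trans-diaxial transition state, C4' is also the carbon farther from the electron-withdrawing C1' oxygen, and inversion there gives the C4' methoxyl trans and the C3' hydroxyl cis to C1'–OH while the same acid in methanol removes both primary TBS ethers.

Compound list
1 | 2,2-dimethyl-1,3-dioxan-5-one | CC1(C)OCC(=O)CO1 | starting material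
2 | potassium 2,2-dimethyl-4H-1,3-dioxin-5-olate | CC1(C)OCC([O-])=CO1.[K+] | intermediate
3 | 2,2-dimethyl-4H-1,3-dioxin-5-yl acetate | CC(=O)OC1=COC(C)(C)OC1 | intermediate
4 | 2-acetoxyacrolein | CC(=O)OC(=C)C=O | intermediate
5 | buta-1,3-diene | C=CC=C | starting material
6 | (S)-1-formylcyclohex-3-en-1-yl acetate | O=C[C@]1(OC(C)=O)CCC=CC1 | intermediate
7 | methyl 3-(4-hydroxy-3-methoxyphenyl)propanoate | COC(=O)CCc1ccc(O)c(OC)c1 | starting material
8 | methyl 3-[4-(allyloxy)-3-methoxyphenyl]propanoate | COC(=O)CCc1ccc(OCC=C)c(OC)c1 | intermediate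
9 | methyl 3-(3-allyl-5-methoxy-4-oxocyclohexa-1,5-dien-1-yl)propanoate (racemic) | COC(=O)CCC1=CC(CC=C)C(=O)C(OC)=C1 | intermediate
10 | methyl 3-(3-allyl-4-hydroxy-5-methoxyphenyl)propanoate | COC(=O)CCc1cc(CC=C)c(O)c(OC)c1 | intermediate
11 | methyl 3-[3-allyl-5-methoxy-4-(trifluoromethylsulfonyloxy)phenyl]propanoate | COC(=O)CCc1cc(CC=C)c(OS(=O)(=O)C(F)(F)F)c(OC)c1 | intermediate
12 | methyl 3-[3-methoxy-5-(2-oxoethyl)-4-(trifluoromethylsulfonyloxy)phenyl]propanoate | COC(=O)CCc1cc(CC=O)c(OS(=O)(=O)C(F)(F)F)c(OC)c1 | intermediate
13 | 2-[3-methoxy-5-(3-methoxy-3-oxopropyl)-2-(trifluoromethylsulfonyloxy)phenyl]acetic acid | COC(=O)CCc1cc(CC(=O)O)c(OS(=O)(=O)C(F)(F)F)c(OC)c1 | intermediate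
14 | (S)-4-benzyloxazolidin-2-one | O=C1N[C@@H](Cc2ccccc2)CO1 | starting material
15 | mixed anhydride of 13 and pivalic acid | COC(=O)CCc1cc(CC(=O)OC(=O)C(C)(C)C)c(OS(=O)(=O)C(F)(F)F)c(OC)c1 | intermediate
16 | (S)-4-benzyl-3-(arylacetyl)oxazolidin-2-one | COC(=O)CCc1cc(CC(=O)N2[C@@H](Cc3ccccc3)COC2=O)c(OS(=O)(=O)C(F)(F)F)c(OC)c1 | intermediate
17 | Z-dibutylboron enolate of 16 | CCCCB(CCCC)O/C(=C\c1cc(CCC(=O)OC)cc(OC)c1OS(=O)(=O)C(F)(F)F)N2[C@@H](Cc3ccccc3)COC2=O | intermediate
18 | dibutylboron aldolate of 19 | CCCCB(CCCC)O[C@H]([C@]1(OC(C)=O)CCC=CC1)[C@H](c2cc(CCC(=O)OC)cc(OC)c2OS(=O)(=O)C(F)(F)F)C(=O)N3[C@@H](Cc4ccccc4)COC3=O | intermediate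
19 | syn-aldol adduct (alpha carbon S, carbinol S, C1' S, auxiliary 4S) | O[C@H]([C@]1(OC(C)=O)CCC=CC1)[C@H](c2cc(CCC(=O)OC)cc(OC)c2OS(=O)(=O)C(F)(F)F)C(=O)N3[C@@H](Cc4ccccc4)COC3=O | intermediate
20 | tetraol aryl triflate (C2 S, C3 R, C1' S) | O[C@H]([C@]1(O)CCC=CC1)[C@H](c2cc(CCCO)cc(OC)c2OS(=O)(=O)C(F)(F)F)CO | intermediate
21 | bis-TBS ether of 20 | O[C@H]([C@]1(O)CCC=CC1)[C@H](c2cc(CCCO[Si](C)(C)C(C)(C)C)cc(OC)c2OS(=O)(=O)C(F)(F)F)CO[Si](C)(C)C(C)(C)C | intermediate
22 | (2S,3R,1'S)-dihydrobenzofuran alkene, bis-TBS | COc1cc(CCCO[Si](C)(C)C(C)(C)C)cc2c1O[C@H]([C@]1(O)CCC=CC1)[C@H]2CO[Si](C)(C)C(C)(C)C | intermediate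
23 | (2S,3R,1'S,3'S,4'R)-epoxide, bis-TBS | COc1cc(CCCO[Si](C)(C)C(C)(C)C)cc2c1O[C@H]([C@]1(O)CC[C@H]3O[C@H]3C1)[C@H]2CO[Si](C)(C)C(C)(C)C | intermediate
24 | target (2S,3R,1'S,3'S,4'S) | COc1cc(CCCO)cc2c1O[C@H]([C@]1(O)CC[C@H](OC)[C@@H](O)C1)[C@H]2CO | target

Total step count: 14.
Longest linear sequence: 11 steps (steps 4–14, from 7). The ring C branch from 1 runs over 9 steps (steps 1–3 and 9–14).

Steps most likely to fail

Step 3. The unactivated parent diene may add too slowly at low temperature. Polymerisation of the enal or acetyl transfer to the catalyst amine could then take over. Enantiofacial discrimination may also be incomplete at the higher temperature that would be needed. The fallback sets out from 4 and 5 and comes back at 19. Catalyst control is given up and the auxiliary of the aldol partner serves as resolving agent. An uncatalysed thermal Diels–Alder reaction (PhMe, 90 °C, sealed tube, BHT) should give racemic 1-formylcyclohex-3-en-1-yl acetate F1. The aldol of step 9 with 16 fixes C2 and C3 through the auxiliary whatever the configuration at C1'. It should therefore give 19 together with its C1' epimer F2. The two diastereomers are separated by chromatography or crystallisation. The same separation would also remove any minor enantiomer carried through from an imperfect catalytic run.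

Step 12. Oxidative addition into a triflate flanked by two ortho substituents on an electron-rich ring may be slow. That leaves time for base-induced S–O cleavage of the triflate, beta-hydride elimination from the secondary alkoxide, or competing six-ring closure through the tertiary hydroxyl. The fallback sets out from 21 and comes back at 22. It is a metal-free closure that keeps the phenol oxygen as O1 and passes through a double inversion at C2.
- MsCl and Et3N (CH2Cl2, 0 °C) should sulfonylate only the secondary hydroxyl to the C2 mesylate F3.
- NaH (THF, 0 °C) lets the C1' alkoxide displace the mesylate with inversion to the spiro-epoxide F4.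
- Et4NOH (dioxane, rt to 50 °C) then cleaves the aryl triflate. The phenoxide of the epoxy phenol F5 opens the epoxide at C2 in a 5-exo-tet mode with a second inversion.

This restores the C1' hydroxyl and gives 22 with net retention at C2.

Step 9. The boron enolate carries an aryl group with two ortho substituents and the aldehyde is neopentyl-like, so the compact boron transition state may be reached slowly. Incomplete conversion, retro-aldol on work-up and eroded diastereoselectivity would follow. The fallback sets out from 13 and 6 and comes back at 20. It changes both the auxiliary and the enolate metal.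
- Acid 13 is coupled with (S)-4-benzylthiazolidine-2-thione (DCC, DMAP, CH2Cl2) to the N-arylacetyl thiazolidinethione F6.
- Enolisation with TiCl4, i-Pr2NEt and N-methylpyrrolidinone (CH2Cl2, −78 to 0 °C) and addition of 6 proceed through a non-chelated chair with longer Ti–O bonds. This should give the syn-aldol thiazolidinethione adduct F7 with the same configuration at C2 and C3.
- LiBH4 as in step 10 removes this more labile auxiliary together with the acetate and reduces the ester, giving 20.

Further compounds
F1 | step 3 | racemic 1-formylcyclohex-3-en-1-yl acetate | O=CC1(OC(C)=O)CCC=CC1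
F2 | step 3 | C1' epimer (1'R) of aldol adduct 19 | O[C@H]([C@@]1(OC(C)=O)CCC=CC1)[C@H](c2cc(CCC(=O)OC)cc(OC)c2OS(=O)(=O)C(F)(F)F)C(=O)N3[C@@H](Cc4ccccc4)COC3=O
F3 | step 12 | C2 mesylate of 21 | CS(=O)(=O)O[C@H]([C@]1(O)CCC=CC1)[C@H](c2cc(CCCO[Si](C)(C)C(C)(C)C)cc(OC)c2OS(=O)(=O)C(F)(F)F)CO[Si](C)(C)C(C)(C)C
F4 | step 12 | C1'–C2 spiro-epoxide (1-oxaspiro[2.5]oct-5-ene, C2 inverted), aryl triflate | O1[C@@H]([C@@]12CCC=CC2)[C@H](c3cc(CCCO[Si](C)(C)C(C)(C)C)cc(OC)c3OS(=O)(=O)C(F)(F)F)CO[Si](C)(C)C(C)(C)C
F5 | step 12 | epoxy phenol from F4 | O1[C@@H]([C@@]12CCC=CC2)[C@H](c3cc(CCCO[Si](C)(C)C(C)(C)C)cc(OC)c3O)CO[Si](C)(C)C(C)(C)C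
F6 | step 9 | (S)-4-benzyl-3-(arylacetyl)thiazolidine-2-thione | COC(=O)CCc1cc(CC(=O)N2[C@@H](Cc3ccccc3)CSC2=S)c(OS(=O)(=O)C(F)(F)F)c(OC)c1
F7 | step 9 | syn-aldol thiazolidinethione adduct | O[C@H]([C@]1(OC(C)=O)CCC=CC1)[C@H](c2cc(CCC(=O)OC)cc(OC)c2OS(=O)(=O)C(F)(F)F)C(=O)N3[C@@H](Cc4ccccc4)CSC3=S
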